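## Retrosynthetic overview

1. Ring locants follow the target's bicyclic name: C1(Me)–C6 epoxide, C2=O, C3–OAc, C4–side chain, C5–OAng. In the side chain C2' carries the ring and the =CH2, C3' is the carbinol, C5'=C6' is the prenyl alkene.
2. 21 ⇐ 20 by a last-step catalyst-controlled epoxidation of the prenyl alkene; 20 ⇐ 18 by one double angeloylation; 18 ⇐ 17 by hydroxyl-directed epoxidation of the enone.
3. 17 ⇐ 16 ⇐ 12: the key step is a semipinacol 1,2-alkenyl shift (C5→C4) of an epoxy quinol ketal, intercepted by Evans–Tishchenko hydride/acetyl transfer from acetaldehyde. It sets C4 and C5 and places the acetate on O-3.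
4. 12 ⇐ epoxy quinone monoketal 3 (from m-cresol) + alkenyllithium 11 (from 2-bromoacrolein, allylmagnesium bromide and 2-methylbut-2-ene).
5. Ring order: the carbocycle comes from the arene; C3–C4 epoxide (made, then consumed in the shift) → C1–C6 epoxide → side-chain oxirane last.

Assumptions: 2-bromoacrolein is bought (it can also be made fresh from acrolein); in step 2 the cinchona salt is defined as the pseudo-enantiomer that gives (1R,6S)-3.

## Route

Step 1
Reactants: 1 m-cresol
Product: 2 4,4-dimethoxy-3-methylcyclohexa-2,5-dien-1-one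
Conditions: PhI(OAc)2 (2.2 equiv), MeOH, 0 °C → rt
Reagents that add atoms: methanol CO
Why: Two successive hypervalent-iodine phenol oxidations (dearomative oxidative ketalization) trap methanol para to the hydroxyl, so the only free carbonyl is the future C5 and the ketal carbon is the future C2.

Step 2
Reactants: 2 4,4-dimethoxy-3-methylcyclohexa-2,5-dien-1-one
Product: 3 (1R,6S)-5,5-dimethoxy-4-methyl-7-oxabicyclo[4.1.0]hept-3-en-2-one
Conditions: t-BuOOH (70% aq), N-benzylcinchonidinium or N-benzylcinchoninium chloride (10 mol %, the pseudo-enantiomer that leads to 3), NaOH (aq, cat.), toluene, 0 °C → rt; recrystallize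
Reagents that add atoms: tert-butyl hydroperoxide CC(C)(C)OO
Why: Weitz–Scheffer epoxidation under chiral phase-transfer catalysis attacks only the unsubstituted enone C=C (the β-methyl alkene is too hindered), and the ion-paired peroxide picks the enantioface, setting both epoxide carbons (future C3 and C4).

Step 3
Reactants: 4 2-bromoacrolein; 5 allylmagnesium bromide
Product: 7 (R)-2-bromohexa-1,5-dien-3-ol, via borinate ester 6 (not isolated)
Conditions: (+)-Ipc2BOMe [from (−)-α-pinene], 5, Et2O, 0 °C → rt; then 4, −78 °C; NaOH, H2O2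
Reagents that add atoms: none
Why: Brown allylboration through a chair transition state; the (−)-α-pinene-derived B-allyl reagent adds to the Re face of the aldehyde and so sets the (R)-carbinol (future C3').

Step 4
Reactants: 7 (R)-2-bromohexa-1,5-dien-3-ol; 8 2-methylbut-2-ene
Product: 9 (R)-2-bromo-6-methylhepta-1,5-dien-3-ol
Conditions: Grubbs II (3 mol %), 8 (neat, excess), 40 °C
Reagents that add atoms: none
Why: Olefin cross-metathesis of the monosubstituted alkene with 2-methylbut-2-ene installs the prenyl terminus; the hindered 2-bromo-1-alkene does not enter metathesis.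

Step 5
Reactants: 9 (R)-2-bromo-6-methylhepta-1,5-dien-3-ol
Product: 10 (R)-[(2-bromo-6-methylhepta-1,5-dien-3-yl)oxy](tert-butyl)dimethylsilane
Conditions: TBSCl, imidazole, DMF, rt
Reagents that add atoms: tert-butyldimethylsilyl chloride CC(C)(C)[Si](C)(C)Cl
Why: Standard silylation; the silyl ether keeps O-3' out of the lithiation, the samarium chemistry and the acetyl transfer.

Step 6
Reactants: 10 (R)-[(2-bromo-6-methylhepta-1,5-dien-3-yl)oxy](tert-butyl)dimethylsilane; 3 (1R,6S)-5,5-dimethoxy-4-methyl-7-oxabicyclo[4.1.0]hept-3-en-2-one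
Product: 12 (1R,2R,6S)-2-[(3R)-3-(tert-butyldimethylsilyloxy)-6-methylhepta-1,5-dien-2-yl]-5,5-dimethoxy-4-methyl-7-oxabicyclo[4.1.0]hept-3-en-2-ol, via alkenyllithium 11 (not isolated)
Conditions: t-BuLi (2.0 equiv), Et2O, −78 °C; then 3, THF, −78 °C; aq NH4Cl
Reagents that add atoms: none
Why: Br–Li exchange followed by 1,2-addition to the only ketone, anti to the epoxide oxygen as in manumycin-type epoxy ketones, so the new OH is cis to the epoxide and the alkenyl group is trans to it (antiperiplanar to the C–O bond that will break).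

Step 7
Reactants: 12 (1R,2R,6S)-2-[(3R)-3-(tert-butyldimethylsilyloxy)-6-methylhepta-1,5-dien-2-yl]-5,5-dimethoxy-4-methyl-7-oxabicyclo[4.1.0]hept-3-en-2-ol; 13 acetaldehyde
Product: 16 (1S,5R,6R)-5-hydroxy-2,2-dimethoxy-3-methyl-6-[(3R)-3-(tert-butyldimethylsilyloxy)-6-methylhepta-1,5-dien-2-yl]cyclohex-3-en-1-yl acetate, via hydroxy ketone 14 (not isolated), via acetaldehyde hemiacetal 15 (not isolated)
Conditions: SmI2 (30 mol %, pre-aged with 13), 13 (10 equiv), THF, −20 → 0 °C
Reagents that add atoms: none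
Why: Proposed new method: a Sm(III)-catalysed semipinacol 1,2-alkenyl shift intercepted by Evans–Tishchenko acetyl transfer, in which the Sm(III) alkoxide of the syn tertiary OH chelates and ionizes the adjacent epoxide C–O bond, the antiperiplanar alkenyl group shifts from the carbinol carbon to that carbon with inversion (side chain trans to the O that stays on the neighbouring carbon), and the released Sm alkoxide adds acetaldehyde and delivers hydride intramolecularly to the new enone carbonyl from its own face, giving the anti-1,3 pattern (C5–OH cis to the side chain, acetate on O-3) before the aldol-type intermediate can dehydrate or epimerize; the closest known reaction types are the SmI2-catalysed tandem semipinacol/Tishchenko reaction of α-hydroxy epoxides (alkyl or aryl shift to a tertiary epoxide carbon, aryl aldehydes) and the Suzuki–Tsuchihashi alkenyl shift, neither shown for an alkenyl shift onto a secondary epoxide carbon of an epoxy quinol ketal with acetaldehyde as hydride and acetyl donor.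

Step 8
Reactants: 16 (1S,5R,6R)-5-hydroxy-2,2-dimethoxy-3-methyl-6-[(3R)-3-(tert-butyldimethylsilyloxy)-6-methylhepta-1,5-dien-2-yl]cyclohex-3-en-1-yl acetate
Product: 17 (1S,5R,6R)-5-hydroxy-6-[(3R)-3-hydroxy-6-methylhepta-1,5-dien-2-yl]-3-methyl-2-oxocyclohex-3-en-1-yl acetate
Conditions: 48% aq HF, MeCN, 0 °C → rt
Reagents that add atoms: water O
Why: Acidic hydrolysis of the allylic dimethyl ketal (allyl-stabilized oxocarbenium) and fluoride desilylation in one operation unveil the C2 enone and the C3' alcohol without touching a stereocenter.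

Step 9
Reactants: 17 (1S,5R,6R)-5-hydroxy-6-[(3R)-3-hydroxy-6-methylhepta-1,5-dien-2-yl]-3-methyl-2-oxocyclohex-3-en-1-yl acetate
Product: 18 (1S,3S,4R,5S,6S)-5-hydroxy-4-[(3R)-3-hydroxy-6-methylhepta-1,5-dien-2-yl]-1-methyl-2-oxo-7-oxabicyclo[4.1.0]heptan-3-yl acetate
Conditions: t-BuOOH (decane), DBU, CH2Cl2, 0 °C
Reagents that add atoms: tert-butyl hydroperoxide CC(C)(C)OO
Why: Weitz–Scheffer epoxidation touches only the enone, and hydrogen-bond delivery of the peroxide by the free pseudo-axial γ-hydroxyl puts the epoxide cis to C5–OH, setting C1 and C6.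

Step 10
Reactants: 18 (1S,3S,4R,5S,6S)-5-hydroxy-4-[(3R)-3-hydroxy-6-methylhepta-1,5-dien-2-yl]-1-methyl-2-oxo-7-oxabicyclo[4.1.0]heptan-3-yl acetate; 19 angelic acid
Product: 20 (1S,3S,4R,5S,6S)-3-acetoxy-1-methyl-4-{(3R)-6-methyl-3-[(Z)-2-methylbut-2-enoyloxy]hepta-1,5-dien-2-yl}-2-oxo-7-oxabicyclo[4.1.0]heptan-5-yl (Z)-2-methylbut-2-enoate
Conditions: 19 (3 equiv), 2,4,6-Cl3C6H2COCl, Et3N, toluene, rt (mixed anhydride); then 18, 75 °C, no DMAP
Reagents that add atoms: none
Why: DMAP-free Yamaguchi-type esterification acylates both secondary alcohols in one step and is the established way to make angelates without Z→E isomerization to tiglates.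

Step 11
Reactants: 20 (1S,3S,4R,5S,6S)-3-acetoxy-1-methyl-4-{(3R)-6-methyl-3-[(Z)-2-methylbut-2-enoyloxy]hepta-1,5-dien-2-yl}-2-oxo-7-oxabicyclo[4.1.0]heptan-5-yl (Z)-2-methylbut-2-enoate
Product: 21 CNP0407453.2
Conditions: ent-Shi ketone (L-fructose-derived, 30 mol %), Oxone, K2CO3, Bu4NHSO4, MeCN/DMM–aq borate buffer (pH ≈ 10), 0 °C, short reaction time
Reagents that add atoms: potassium peroxymonosulfate [K+].[O-]S(=O)(=O)OO
Why: Shi asymmetric epoxidation; the chiral dioxirane reacts only with the electron-rich trisubstituted prenyl alkene (not the 1,1-disubstituted alkene, the angelates or the ketone) and the L-fructose-derived catalyst gives the (S)-oxirane.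

## Compound list

1 | m-cresol (3-methylphenol) | Cc1cccc(O)c1 | starting material
2 | 4,4-dimethoxy-3-methylcyclohexa-2,5-dien-1-one | COC1(OC)C=CC(=O)C=C1C | intermediate
3 | (1R,6S)-5,5-dimethoxy-4-methyl-7-oxabicyclo[4.1.0]hept-3-en-2-one | O=C1C=C(C)C(OC)(OC)[C@H]2O[C@@H]12 | intermediate
4 | 2-bromoacrolein (2-bromoprop-2-enal) | C=C(Br)C=O | starting material
5 | allylmagnesium bromide | C=CC[Mg]Br | starting material
6 | (R)-2-bromohexa-1,5-dien-3-yl bis(isopinocampheyl)borinate | C=C(Br)[C@@H](CC=C)OB([C@H]1C[C@H]2C[C@@H]([C@@H]1C)C2(C)C)[C@H]1C[C@H]2C[C@@H]([C@@H]1C)C2(C)C | intermediate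
7 | (R)-2-bromohexa-1,5-dien-3-ol | C=C(Br)[C@@H](CC=C)O | intermediate
8 | 2-methylbut-2-ene | CC=C(C)C | starting material
9 | (R)-2-bromo-6-methylhepta-1,5-dien-3-ol | C=C(Br)[C@@H](CC=C(C)C)O | intermediate
10 | (R)-[(2-bromo-6-methylhepta-1,5-dien-3-yl)oxy](tert-butyl)dimethylsilane | C=C(Br)[C@@H](CC=C(C)C)O[Si](C)(C)C(C)(C)C | intermediate
11 | (R)-[3-(tert-butyldimethylsilyloxy)-6-methylhepta-1,5-dien-2-yl]lithium | [Li]C(=C)[C@@H](CC=C(C)C)O[Si](C)(C)C(C)(C)C | intermediate
12 | (1R,2R,6S)-2-[(3R)-3-(tert-butyldimethylsilyloxy)-6-methylhepta-1,5-dien-2-yl]-5,5-dimethoxy-4-methyl-7-oxabicyclo[4.1.0]hept-3-en-2-ol (OH cis to the epoxide) | C=C([C@]1(O)C=C(C)C(OC)(OC)[C@H]2O[C@@H]12)[C@@H](CC=C(C)C)O[Si](C)(C)C(C)(C)C | intermediate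
13 | acetaldehyde | CC=O | starting material
14 | (5S,6S)-6-[(3R)-3-(tert-butyldimethylsilyloxy)-6-methylhepta-1,5-dien-2-yl]-5-hydroxy-4,4-dimethoxy-3-methylcyclohex-2-en-1-one (present as Sm(III) alkoxide, drawn as the alcohol) | C=C([C@@H]1C(=O)C=C(C)C(OC)(OC)[C@H]1O)[C@@H](CC=C(C)C)O[Si](C)(C)C(C)(C)C | intermediate
15 | O-5 (1-hydroxyethyl) hemiacetal of 14 (present as Sm(III) alkoxide, hemiacetal carbon undefined) | C=C([C@@H]1C(=O)C=C(C)C(OC)(OC)[C@H]1OC(C)O)[C@@H](CC=C(C)C)O[Si](C)(C)C(C)(C)C | intermediate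
16 | (1S,5R,6R)-5-hydroxy-2,2-dimethoxy-3-methyl-6-[(3R)-3-(tert-butyldimethylsilyloxy)-6-methylhepta-1,5-dien-2-yl]cyclohex-3-en-1-yl acetate | C=C([C@@H]1[C@H](O)C=C(C)C(OC)(OC)[C@H]1OC(C)=O)[C@@H](CC=C(C)C)O[Si](C)(C)C(C)(C)C | intermediate
17 | (1S,5R,6R)-5-hydroxy-6-[(3R)-3-hydroxy-6-methylhepta-1,5-dien-2-yl]-3-methyl-2-oxocyclohex-3-en-1-yl acetate | C=C([C@@H]1[C@H](O)C=C(C)C(=O)[C@H]1OC(C)=O)[C@@H](CC=C(C)C)O | intermediate
18 | (1S,3S,4R,5S,6S)-5-hydroxy-4-[(3R)-3-hydroxy-6-methylhepta-1,5-dien-2-yl]-1-methyl-2-oxo-7-oxabicyclo[4.1.0]heptan-3-yl acetate | C=C([C@@H]1[C@H](O)[C@@H]2O[C@]2(C)C(=O)[C@H]1OC(C)=O)[C@@H](CC=C(C)C)O | intermediate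
19 | angelic acid [(Z)-2-methylbut-2-enoic acid] | C/C=C(/C)C(=O)O | starting material
20 | (1S,3S,4R,5S,6S)-3-acetoxy-1-methyl-4-{(3R)-6-methyl-3-[(Z)-2-methylbut-2-enoyloxy]hepta-1,5-dien-2-yl}-2-oxo-7-oxabicyclo[4.1.0]heptan-5-yl (Z)-2-methylbut-2-enoate | C=C([C@@H]1[C@H](OC(=O)/C(C)=C\C)[C@@H]2O[C@]2(C)C(=O)[C@H]1OC(C)=O)[C@@H](CC=C(C)C)OC(=O)/C(C)=C\C | intermediate
21 | CNP0407453.2: (1S,3S,4R,5S,6S)-3-acetoxy-4-{(3R)-4-[(2S)-3,3-dimethyloxiran-2-yl]-3-[(Z)-2-methylbut-2-enoyloxy]but-1-en-2-yl}-1-methyl-2-oxo-7-oxabicyclo[4.1.0]heptan-5-yl (Z)-2-methylbut-2-enoate | C=C([C@@H]1[C@H](OC(=O)/C(C)=C\C)[C@@H]2O[C@]2(C)C(=O)[C@H]1OC(C)=O)[C@@H](C[C@@H]1OC1(C)C)OC(=O)/C(C)=C\C | target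

## Step count and risks

Total steps: 11. Longest linear sequence: 9 (steps 3–11); the ring branch (steps 1–2) joins at step 6.

Steps most likely to fail:

Step 7 (proposed new tandem shift/acetyl transfer). The Sm(III) species may be too weak a Lewis acid to open the epoxide at a secondary carbon, or the intermediate may dehydrate. The fallback uses two known reactions. It sets out from 12: silylation (TMSOTf, 2,6-lutidine, CH2Cl2, −78 °C) gives the tertiary trimethylsilyl ether F1. BF3·OEt2 (CH2Cl2, −78 °C, Suzuki–Tsuchihashi rearrangement) then gives hydroxy ketone 14, now isolated cold. A separate Evans–Tishchenko reduction (SmI2 15 mol %, acetaldehyde 13, THF, −10 °C) returns to the route at 16.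

Step 9 (facial selectivity of the enone epoxidation). Without effective hydroxyl delivery the peroxide would add trans to the pseudo-axial C5–OH. The fallback replaces nucleophilic epoxidation by a vanadium-directed one on an allylic alcohol. It sets out from 17, which is bis-angeloylated under the step 10 conditions to the enone bis-angelate F2. Luche reduction (NaBH4, CeCl3·7H2O, MeOH, −78 °C; axial hydride, equatorial carbinol trans to the acetate) gives the allylic alcohol F3. VO(acac)2/t-BuOOH (CH2Cl2, 0 °C) epoxidizes syn to that hydroxyl, on the face of the C5 ester, to give the epoxy alcohol F4. Dess–Martin oxidation then comes back to the route at 20; compound 18 is bypassed.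

Step 10 (double angeloylation of two hindered secondary alcohols on a base- and heat-sensitive epoxy ketone). The fallback builds the Z-alkene on the ester instead of acylating with preformed angelic acid. It sets out from 18, which is acylated with 2-(diphenoxyphosphoryl)propanoic acid (EDC·HCl, DMAP cat., CH2Cl2, 0 °C) to the bis-phosphonate F5. An Ando-type Z-selective Horner–Wadsworth–Emmons reaction with acetaldehyde 13 (NaI, DBU, THF, −78 → 0 °C) makes both (Z)-2-methylbut-2-enoates and comes back at 20.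

## Further compounds

F1 | step 7 | (1R,2R,6S)-2-[(3R)-3-(tert-butyldimethylsilyloxy)-6-methylhepta-1,5-dien-2-yl]-5,5-dimethoxy-4-methyl-2-(trimethylsilyloxy)-7-oxabicyclo[4.1.0]hept-3-ene | C=C([C@]1(O[Si](C)(C)C)C=C(C)C(OC)(OC)[C@H]2O[C@@H]12)[C@@H](CC=C(C)C)O[Si](C)(C)C(C)(C)C
F2 | step 9 | enone bis-angelate: (1S,5R,6R)-1-acetoxy-3-methyl-6-{(3R)-6-methyl-3-[(Z)-2-methylbut-2-enoyloxy]hepta-1,5-dien-2-yl}-2-oxocyclohex-3-en-5-yl (Z)-2-methylbut-2-enoate | C=C([C@@H]1[C@H](OC(=O)/C(C)=C\C)C=C(C)C(=O)[C@H]1OC(C)=O)[C@@H](CC=C(C)C)OC(=O)/C(C)=C\C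
F3 | step 9 | allylic alcohol from F2 (C2 carbinol trans to the acetate, cis to the C5 ester) | C=C([C@@H]1[C@H](OC(=O)/C(C)=C\C)C=C(C)[C@H](O)[C@H]1OC(C)=O)[C@@H](CC=C(C)C)OC(=O)/C(C)=C\C
F4 | step 9 | epoxy alcohol from F3 (C1–C6 epoxide cis to the C2 hydroxyl) | C=C([C@@H]1[C@H](OC(=O)/C(C)=C\C)[C@@H]2O[C@]2(C)[C@H](O)[C@H]1OC(C)=O)[C@@H](CC=C(C)C)OC(=O)/C(C)=C\C
F5 | step 10 | bis[2-(diphenoxyphosphoryl)propanoate] of 18 | C=C([C@@H]1[C@H](OC(=O)C(C)P(=O)(Oc3ccccc3)Oc4ccccc4)[C@@H]2O[C@]2(C)C(=O)[C@H]1OC(C)=O)[C@@H](CC=C(C)C)OC(=O)C(C)P(=O)(Oc1ccccc1)Oc1ccccc1
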